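**Conventions.** C7 is the benzylic carbon, C8 the carbon that bears the aryloxy group, C9 the hydroxymethyl carbon. Ring A is the 4-hydroxy-3-methoxyphenyl ring on C7; ring B is the 4-hydroxy-2,6-dimethoxyphenyl ring on the C8 oxygen. The target is compound 14 and the 7-deoxy compound is 12.

## Analysis of the target

Compound 14 is an open-chain arylglycerol β-aryl ether. Its C7–C8–C9 chain carries ring A and a hydroxyl on C7, the oxygen of ring B on C8, and a primary alcohol at C9. The only stereocentres are C7 and C8, both S and adjacent, which is the threo series (C7–OH and C8–OAr on the same side of the zigzag chain). No ring links them, so nothing relays configuration from one to the other.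

Two groups are fragile. The C7 alcohol is a p-hydroxybenzylic alcohol and ionises to a quinone methide in acid or base, which epimerises C7. Ring B is a hydroquinone monoether, which oxidants convert to a quinone with loss of the C8–O bond.

The hard points are three:
- the ether oxygen lies between two methoxy groups, so it is a poor nucleophile towards a secondary carbon;
- the 1,2-relationship must be controlled in an acyclic system;
- the last operations must spare the labile benzylic alcohol.

The strategy rests on one feature: C7 is a benzylic carbon para to the free C4 hydroxyl of ring A. Flavin-dependent 4-alkylphenol oxidases of the vanillyl alcohol oxidase family dehydrogenate exactly this motif to a p-quinone methide and hydrate it on one face. Ring B has oxygen, not carbon, para to its hydroxyl and cannot react this way. The C7–O bond can therefore be made last, on the unprotected 7-deoxy compound 12.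

## Retrosynthetic reasoning

**14 to 12 (C7–O bond).** The C7–O bond is cut first. Forward, an aerobic flavoenzyme removes hydride from C7 of 12, and the bound quinone methide 13 is hydrated on one face. This places the most sensitive group of the molecule in the final step and needs no protecting group afterwards. C7 is set on a substrate whose C8 is already fixed, so an error at C7 appears as a separable diastereomer, not as the enantiomer. C8 is R in 12 and S in 14 only because the new oxygen raises the priority of C7; nothing moves in space. The forward step has to oxidise C7 only, hydrate one face of 13, avoid tautomerisation and a second oxidation, and leave ring B alone.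

**12 to 11 (two O–benzyl bonds).** Both phenols of 12 are traced back to benzyl ethers in 11. Hydrogenolysis is clean here because C7 is still a methylene group: 11 has no benzylic C–O bond other than the two protecting groups.

**11 to 10 (oxidation level of C9).** The primary alcohol is traced to the carboxylic acid 10. The acid is the directing group for the step that sets C8, and C9 is carried at the ester or acid level from the start, so no oxidative unmasking is needed.

**10 to 9 (C8–H and C7–H bonds).** The C8 stereocentre is traced to the Z acrylic acid 9 by asymmetric hydrogenation. The stereocentre is created after the C8–O bond already exists, so no substitution at a secondary carbon by the hindered ring B oxygen is ever required. The forward reaction has to deliver hydrogen to one face of a trisubstituted enol ether and leave the benzyl ethers untouched.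

**9 to 6 and 7 (C7=C8 bond).** The alkene is cut by an aldol condensation between the aryloxyacetate 6 and aldehyde 7, through ester 8. This is the convergent step: it joins the ring A fragment, which supplies C7, to the fragment carrying ring B, C8 and C9. The forward reaction has to give the Z geometry, which is the thermodynamically preferred one (ring A trans to the carboxyl group).

**6 to 5 to 3 (benzyl group; ring B C4–O bond).** The benzyl ether 6 comes from phenol 5, whose hydroxyl is traced to the formyl group of 3 by a Baeyer–Villiger oxidation through formate 4. The two oxygens of ring B are thus different from the outset: the hindered one is the phenol of 1, and the other is generated from carbon. No selective protection of a symmetrical hydroquinone is needed.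

**3 to 1 and 2 (O–C8 bond).** The congested aryl ether is cut to the phenol 1 and the primary halide 2. An SN2 reaction at an unhindered, carbonyl-activated carbon is the easiest way to attach anything to an oxygen flanked by two methoxy groups. Compound 2 supplies C8 and C9.

## Alternatives that were turned down

**Alternative 1: decarboxylative arylation at C7 (ring A C1–C7 bond).**
- Disconnection and key step: the dioxolane acid A2 and the aryl bromide A3 are coupled under blue light with Ir[dF(CF3)ppy]2(dtbbpy)PF6, NiCl2(dme), 4,4'-di-tert-butyl-2,2'-bipyridine and Cs2CO3. The carboxylate of A2 loses CO2, nickel captures the C7 radical, and reductive elimination gives the trans dioxolane A1.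
- For: C8 comes from the chiral pool. α-Oxygenated acids are good partners in this type of coupling. The five-membered ring gives a clear reason for the trans outcome, since the radical is intercepted on the face away from the C8 side chain.
- Against: A1 contains neither ring B nor the C8–O–aryl bond. After acetonide cleavage the C7 and C8 hydroxyls must be told apart. The C8 hydroxyl must then be arylated with retention by an electron-rich aryl group carrying two ortho methoxy groups. The alcohol is the stereogenic partner, so no SN2 route is open; only a C–O coupling or an SNAr reaction on an activated arene with later adjustment remains. The hardest bond of the target is thus left to the end, on a fragile benzylic diol, and the count rises well above ten steps.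
- Comparison: the key bond formation of this alternative is closer to established chemistry than the enzymatic step, and that point goes to it. The chosen route instead makes the hindered ether in step 1 by alkylation with a primary halide and needs roughly half the steps.

**Alternative 2: asymmetric γ-aryloxyallylboration (C7–C8 bond).**
- Disconnection and key step: the allyl aryl ether A5 is lithiated with s-BuLi and trapped with (+)-B-methoxydiisopinocampheylborane. BF3·OEt2 releases the (Z)-γ-aryloxyallylborane, which adds to aldehyde A6 through a chair transition state to give the syn homoallylic alcohol A4. The vinyl group is then cleaved and reduced to C9.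
- For: one step forms the C7–C8 bond and both stereocentres under reagent control. The Z borane leads to the threo series by the closed transition state. Ring B is already attached, and the route is short.
- Against: the known reaction uses alkyl allyl ethers whose oxygen chelates lithium and holds the Z geometry. In A5 the oxygen is an aryl ether oxygen of low basicity between two methoxy groups. Wittig rearrangement of the lithiated ether and ring metalation next to the methoxy groups compete. The vinyl group must later be cleaved oxidatively in the presence of two very electron-rich arenes, and the cleavage passes through an α-aryloxy aldehyde in which C8 can epimerise.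
- Comparison: this alternative is stronger in that its key step extends a known asymmetric reaction and sets two centres at once. The chosen route offers in exchange no organolithium chemistry on the sensitive ether, C9 at the right oxidation level throughout, and a C8 centre that is never next to an aldehyde.

**Alternative 3: dynamic kinetic transfer hydrogenation of a racemic keto ester (C7–H bond).**
- Disconnection and key step: the racemic keto ester A8 would come from C-acylation of the enolate of 6 by a ring A acyl donor. It is reduced with RuCl(p-cymene)[(R,R)-TsDPEN] in HCO2H/NEt3 while C8 racemises through the enol, giving the hydroxy ester A7. Ester reduction and hydrogenolysis follow.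
- For: it shares 6 with the chosen route, sets both centres in one catalytic step, needs no enzyme development and is the shortest of all at about six steps. On precedent and on step count it is stronger than the chosen strategy.
- Against: the diastereomer series depends on a syn/anti preference that varies with the α-substituent. Here that substituent is an unusually bulky, doubly ortho-substituted aryloxy group. The ketone is deactivated by the para oxygen of ring A, so reduction may not stay slower than racemisation in the required sense. The benzyl ethers must finally be removed next to the benzylic alcohol.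
- Comparison: the chosen strategy sets the two centres independently: C8 by a hydrogenation with direct substrate-class precedent, C7 by the enzyme. The threo or erythro outcome therefore does not depend on one substrate-controlled preference, the other C7 epimer is accessible by changing the enzyme variant, and the final step is free of protecting groups. The price is an unproven key step.

Key step: step 8

Assumption: the enantiomer of the spiro ligand that gives the 2R acid 10 from the Z acid 9 can be identified in a first run; the route is written for it.

Assumption: a variant of vanillyl alcohol oxidase that accepts 12 can be obtained by structure-guided mutagenesis and screening; the route rests on this.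

## Route

Step 1
Reactants: 1 4-hydroxy-3,5-dimethoxybenzaldehyde (syringaldehyde); 2 ethyl bromoacetate
Product: 3 ethyl (4-formyl-2,6-dimethoxyphenoxy)acetate
Conditions: K2CO3, DMF, 60 °C
Reagents that add atoms: none
Why: Williamson ether synthesis; the phenoxide of 1, made more acidic by the para formyl group, displaces bromide from the primary, carbonyl-activated halide 2, and the two ortho methoxy groups do not hinder an SN2 reaction at such an open electrophile.

Step 2
Reactants: 3 ethyl (4-formyl-2,6-dimethoxyphenoxy)acetate
Product: 5 ethyl (4-hydroxy-2,6-dimethoxyphenoxy)acetate, via aryl formate 4 (not isolated)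
Conditions: mCPBA, CH2Cl2, 0 °C to rt; then K2CO3 (cat.), EtOH, rt
Reagents that add atoms: mCPBA (3-chloroperoxybenzoic acid), OOC(=O)c1cccc(Cl)c1
Why: Baeyer–Villiger (Dakin-type) oxidation; in the Criegee adduct the electron-rich trioxygenated aryl group migrates in preference to hydride and gives formate 4, and catalytic ethoxide then transfers the formyl group to ethanol without changing the ethyl ester.

Step 3
Reactants: 5 ethyl (4-hydroxy-2,6-dimethoxyphenoxy)acetate
Product: 6 ethyl [4-(benzyloxy)-2,6-dimethoxyphenoxy]acetate
Conditions: BnBr, K2CO3, acetone, reflux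
Reagents that add atoms: benzyl bromide, BrCc1ccccc1
Why: Williamson benzylation of an unhindered phenol; carbonate is too weak to enolise the ester, so only the phenoxide reacts.

Step 4
Reactants: 6 ethyl [4-(benzyloxy)-2,6-dimethoxyphenoxy]acetate; 7 4-(benzyloxy)-3-methoxybenzaldehyde (O-benzylvanillin)
Product: 9 (Z)-2-[4-(benzyloxy)-2,6-dimethoxyphenoxy]-3-[4-(benzyloxy)-3-methoxyphenyl]prop-2-enoic acid, via ethyl ester 8 (not isolated)
Conditions: NaH (1.2 equiv), EtOH (cat.), THF, 0 °C to rt; then 2 M NaOH (aq), 50 °C; HCl; recrystallisation
Reagents that add atoms: sodium hydroxide (oxygen of the acid hydroxyl), [Na+].[OH-]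
Why: Claisen-type aldol condensation; the enolate of 6 adds to the non-enolisable aldehyde 7 and the aldolate eliminates by E1cB under equilibrating conditions, which should favour the Z ester 8 with ring A trans to the carboxyl carbon. Hydroxide then saponifies 8, and crystallisation of acid 9 should remove any E isomer.

Step 5
Reactants: 9 (Z)-2-[4-(benzyloxy)-2,6-dimethoxyphenoxy]-3-[4-(benzyloxy)-3-methoxyphenyl]prop-2-enoic acid
Product: 10 (R)-2-[4-(benzyloxy)-2,6-dimethoxyphenoxy]-3-[4-(benzyloxy)-3-methoxyphenyl]propanoic acid
Conditions: [Ir(cod)(SIPHOX)]BArF (1 mol%, ligand enantiomer chosen for the 2R acid; SIPHOX = 7-[bis(3,5-di-tert-butylphenyl)phosphino]-7'-(oxazolin-2-yl)-1,1'-spirobiindane, BArF = B[3,5-(CF3)2C6H3]4), H2 (6 atm), NEt3 (0.5 equiv), MeOH, rt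
Reagents that add atoms: none
Why: Carboxylate-directed asymmetric hydrogenation of an α-aryloxy acrylic acid by a chiral spiro phosphine–oxazoline complex of monovalent iridium; the carboxylate binds the trivalent iridium dihydride, and the rigid spirobiindane pocket admits only one alkene face, so both hydrogens are delivered cis and C8 is set as R. Aryl benzyl ethers are inert to this homogeneous catalyst.

Step 6
Reactants: 10 (R)-2-[4-(benzyloxy)-2,6-dimethoxyphenoxy]-3-[4-(benzyloxy)-3-methoxyphenyl]propanoic acid
Product: 11 (R)-2-[4-(benzyloxy)-2,6-dimethoxyphenoxy]-3-[4-(benzyloxy)-3-methoxyphenyl]propan-1-ol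
Conditions: BH3·THF, THF, 0 °C to rt; then H2O
Reagents that add atoms: none
Why: Borane reduction of a carboxylic acid through the acyloxyborane; the medium is never basic, so the C8 centre next to the carboxyl group is not at risk, and ethers are untouched.

Step 7
Reactants: 11 (R)-2-[4-(benzyloxy)-2,6-dimethoxyphenoxy]-3-[4-(benzyloxy)-3-methoxyphenyl]propan-1-ol
Product: 12 (R)-4-{[1-hydroxy-3-(4-hydroxy-3-methoxyphenyl)propan-2-yl]oxy}-3,5-dimethoxyphenol
Conditions: H2 (1 atm), Pd/C, EtOAc/EtOH, rt, inert atmosphere on work-up
Reagents that add atoms: none
Why: Hydrogenolysis of the two aryl benzyl ethers on palladium; the C8–O bond is a non-benzylic alkyl aryl ether and C7 carries no oxygen yet, so no other bond can be cleaved.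

Step 8
Reactants: 12 (R)-4-{[1-hydroxy-3-(4-hydroxy-3-methoxyphenyl)propan-2-yl]oxy}-3,5-dimethoxyphenol
Product: 14 (1S,2S)-1-(4-hydroxy-3-methoxyphenyl)-2-(4-hydroxy-2,6-dimethoxyphenoxy)propane-1,3-diol, via quinone methide 13 (not isolated)
Conditions: engineered vanillyl alcohol oxidase variant (covalent FAD, enlarged substrate cavity, Asp170 kept), O2 (air), catalase, KH2PO4/K2HPO4 buffer pH 8.0, 10% DMSO, 25 °C
Reagents that add atoms: water, O
Why: Proposed new method: the enzyme binds ring A as its phenolate, the oxidised flavin takes hydride from C7 (the only C–H para to a phenol oxygen in 12), and the planar quinone methide 13 stays in the closed cavity. A water molecule activated by the active-site aspartate then adds to C7 of 13 from the face it occupies, forming the C7–O bond and re-aromatising ring A, while O2 reoxidises the flavin to give H2O2, which catalase removes before it can attack ring B. The closest known reaction type is the hydroxylation of 4-ethylphenol, 4-propylphenol and 4-alkylguaiacols by vanillyl alcohol oxidase to (R)-1-(4-hydroxyphenyl)alkanols; new here is a substrate branching at C8 into an aryloxy and a hydroxymethyl group, for which the cavity must be widened by mutagenesis. No ring is closed. The new C7 centre is controlled by the enzyme through the position of the bound water relative to 13: the spatial sense of the known R products corresponds to 7S here, because C8 with its oxygen outranks ring A, and the fixed C8 centre is only a secondary bias. The step needs face selectivity at C7, hydration in preference to loss of the C8 proton to an enol ether, no second oxidation of 14 to the C7 ketone, and an untouched ring B. The substrate helps in three ways: ring B has oxygen and not carbon para to its hydroxyl and offers no hydride; the polar C9 hydroxyl and ether oxygen should keep water near C7 (dry pockets around long alkyl chains are what turn these enzymes towards alkenes); and attack of the C9 hydroxyl on C7 would give a strained oxetane. Because C8 is already single-configured, an error at C7 gives the erythro diastereomer, which is separable.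

## Compound list

1 | 4-hydroxy-3,5-dimethoxybenzaldehyde (syringaldehyde) | COc1cc(C=O)cc(OC)c1O | starting material
2 | ethyl bromoacetate | CCOC(=O)CBr | starting material
3 | ethyl (4-formyl-2,6-dimethoxyphenoxy)acetate | CCOC(=O)COc1c(OC)cc(C=O)cc1OC | intermediate
4 | ethyl [4-(formyloxy)-2,6-dimethoxyphenoxy]acetate (aryl formate, not isolated) | CCOC(=O)COc1c(OC)cc(OC=O)cc1OC | intermediate
5 | ethyl (4-hydroxy-2,6-dimethoxyphenoxy)acetate | CCOC(=O)COc1c(OC)cc(O)cc1OC | intermediate
6 | ethyl [4-(benzyloxy)-2,6-dimethoxyphenoxy]acetate | CCOC(=O)COc1c(OC)cc(OCc2ccccc2)cc1OC | intermediate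
7 | 4-(benzyloxy)-3-methoxybenzaldehyde (O-benzylvanillin) | COc1cc(C=O)ccc1OCc1ccccc1 | starting material
8 | ethyl (Z)-2-[4-(benzyloxy)-2,6-dimethoxyphenoxy]-3-[4-(benzyloxy)-3-methoxyphenyl]prop-2-enoate (not isolated) | CCOC(=O)/C(=C/c1ccc(OCc2ccccc2)c(OC)c1)Oc1c(OC)cc(OCc2ccccc2)cc1OC | intermediate
9 | (Z)-2-[4-(benzyloxy)-2,6-dimethoxyphenoxy]-3-[4-(benzyloxy)-3-methoxyphenyl]prop-2-enoic acid | OC(=O)/C(=C/c1ccc(OCc2ccccc2)c(OC)c1)Oc1c(OC)cc(OCc2ccccc2)cc1OC | intermediate
10 | (R)-2-[4-(benzyloxy)-2,6-dimethoxyphenoxy]-3-[4-(benzyloxy)-3-methoxyphenyl]propanoic acid | COc1cc(C[C@H](C(=O)O)Oc2c(OC)cc(OCc3ccccc3)cc2OC)ccc1OCc1ccccc1 | intermediate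
11 | (R)-2-[4-(benzyloxy)-2,6-dimethoxyphenoxy]-3-[4-(benzyloxy)-3-methoxyphenyl]propan-1-ol | COc1cc(C[C@H](CO)Oc2c(OC)cc(OCc3ccccc3)cc2OC)ccc1OCc1ccccc1 | intermediate
12 | (R)-4-{[1-hydroxy-3-(4-hydroxy-3-methoxyphenyl)propan-2-yl]oxy}-3,5-dimethoxyphenol | COc1cc(C[C@H](CO)Oc2c(OC)cc(O)cc2OC)ccc1O | intermediate
13 | 4-[(2R)-3-hydroxy-2-(4-hydroxy-2,6-dimethoxyphenoxy)propylidene]-2-methoxycyclohexa-2,5-dien-1-one (enzyme-bound quinone methide, exocyclic alkene geometry not defined, not isolated) | COC1=CC(=C[C@H](CO)Oc2c(OC)cc(O)cc2OC)C=CC1=O | intermediate
14 | (1S,2S)-1-(4-hydroxy-3-methoxyphenyl)-2-(4-hydroxy-2,6-dimethoxyphenoxy)propane-1,3-diol | COc1cc([C@H](O)[C@H](CO)Oc2c(OC)cc(O)cc2OC)ccc1O | target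

## Step count and risks

Total: 8 steps. Longest linear sequence: 8 steps (1 to 14); aldehyde 7 enters at step 4.

**Step 8 (key step, the proposed new method).**
- What may go wrong: the branched substrate may not bind productively in a cavity evolved for small 4-alkylphenols. If it does bind, the quinone methide may lose the C8 proton instead of being hydrated, water may attack the wrong face, the product may be oxidised a second time at C7, or ring B may autoxidise at the pH the enzyme prefers.
- Why no direct chemical oxidation of 12: ring B, a 4-alkoxyphenol, would be oxidised to a quinone with loss of the C8 ether before ring A gave its quinone methide.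
- Fallback (known chemistry, an auxiliary-controlled syn glycolate aldol): it sets out from 6 and returns at 14. Saponification of 6 (LiOH, THF/H2O) gives [4-(benzyloxy)-2,6-dimethoxyphenoxy]acetic acid F1. Its pivaloyl mixed anhydride acylates lithiated (R)-4-benzyl-1,3-oxazolidin-2-one to give (4R)-4-benzyl-3-{[4-(benzyloxy)-2,6-dimethoxyphenoxy]acetyl}-1,3-oxazolidin-2-one F2. The Z boron enolate (Bu2BOTf, i-Pr2NEt, CH2Cl2, −78 to 0 °C) adds to aldehyde 7 through a chair transition state and should give the syn aldol (4R)-4-benzyl-3-{(2R,3S)-2-[4-(benzyloxy)-2,6-dimethoxyphenoxy]-3-[4-(benzyloxy)-3-methoxyphenyl]-3-hydroxypropanoyl}-1,3-oxazolidin-2-one F3. LiBH4 in wet THF removes the auxiliary and gives (1S,2S)-2-[4-(benzyloxy)-2,6-dimethoxyphenoxy]-1-[4-(benzyloxy)-3-methoxyphenyl]propane-1,3-diol F4. Brief hydrogenolysis (H2, Pd/C, EtOAc) then gives 14; it must be stopped before the benzylic C7–O bond is attacked.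

**Step 5 (asymmetric hydrogenation).**
- What may go wrong: the doubly ortho-substituted aryloxy group may crowd the alkene, or its methoxy oxygens may compete for the metal, giving slow turnover or lower face selectivity. Any E isomer left in 9 would erode the enantiomeric purity.
- Fallback (chiral pool plus SN2 inversion): it sets out from 1 and returns at 12. Commercial 1-(benzyloxy)-4-bromo-2-methoxybenzene A3 is converted to [4-(benzyloxy)-3-methoxyphenyl]magnesium bromide F5. With CuI catalysis this opens commercial (S)-benzyl glycidyl ether at the terminal carbon to give (S)-1-(benzyloxy)-3-[4-(benzyloxy)-3-methoxyphenyl]propan-2-ol F6. A Mitsunobu reaction with the acidic phenol 1 (PPh3, DIAD, THF) inverts C8 and gives (R)-4-({1-(benzyloxy)-3-[4-(benzyloxy)-3-methoxyphenyl]propan-2-yl}oxy)-3,5-dimethoxybenzaldehyde F7. Baeyer–Villiger oxidation (mCPBA, CH2Cl2) gives (R)-4-({1-(benzyloxy)-3-[4-(benzyloxy)-3-methoxyphenyl]propan-2-yl}oxy)-3,5-dimethoxyphenyl formate F8. Methanolysis (K2CO3, MeOH) gives (R)-4-({1-(benzyloxy)-3-[4-(benzyloxy)-3-methoxyphenyl]propan-2-yl}oxy)-3,5-dimethoxyphenol F9. Hydrogenolysis of the three benzyl ethers (H2, Pd/C) gives 12.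

**Step 4 (condensation).**
- What may go wrong: the aldol addition to the electron-rich aldehyde may reverse faster than the aldolate eliminates, the ester may self-condense, or a mixture of alkene geometries may form.
- Fallback (stepwise kinetic aldol, then a separate elimination): it sets out from 6 and returns at 8. The lithium enolate of 6 (LDA, THF, −78 °C) adds to 7 to give ethyl 2-[4-(benzyloxy)-2,6-dimethoxyphenoxy]-3-[4-(benzyloxy)-3-methoxyphenyl]-3-hydroxypropanoate F10 as a diastereomer mixture. Acetylation (Ac2O, DMAP, pyridine) gives ethyl 3-acetoxy-2-[4-(benzyloxy)-2,6-dimethoxyphenoxy]-3-[4-(benzyloxy)-3-methoxyphenyl]propanoate F11. E1cB elimination with DBU in toluene at 80 °C gives 8, which is saponified to 9 as in the second stage of step 4.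

## Further compounds

F1 | step 8 | [4-(benzyloxy)-2,6-dimethoxyphenoxy]acetic acid | OC(=O)COc1c(OC)cc(OCc2ccccc2)cc1OC
F2 | step 8 | (4R)-4-benzyl-3-{[4-(benzyloxy)-2,6-dimethoxyphenoxy]acetyl}-1,3-oxazolidin-2-one | O=C(COc1c(OC)cc(OCc2ccccc2)cc1OC)N1[C@H](Cc2ccccc2)COC1=O
F3 | step 8 | (4R)-4-benzyl-3-{(2R,3S)-2-[4-(benzyloxy)-2,6-dimethoxyphenoxy]-3-[4-(benzyloxy)-3-methoxyphenyl]-3-hydroxypropanoyl}-1,3-oxazolidin-2-one | COc1cc([C@H](O)[C@H](C(=O)N2[C@H](Cc3ccccc3)COC2=O)Oc2c(OC)cc(OCc3ccccc3)cc2OC)ccc1OCc1ccccc1
F4 | step 8 | (1S,2S)-2-[4-(benzyloxy)-2,6-dimethoxyphenoxy]-1-[4-(benzyloxy)-3-methoxyphenyl]propane-1,3-diol | COc1cc([C@H](O)[C@H](CO)Oc2c(OC)cc(OCc3ccccc3)cc2OC)ccc1OCc1ccccc1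
F5 | step 5 | [4-(benzyloxy)-3-methoxyphenyl]magnesium bromide | COc1cc([Mg]Br)ccc1OCc1ccccc1
F6 | step 5 | (S)-1-(benzyloxy)-3-[4-(benzyloxy)-3-methoxyphenyl]propan-2-ol | COc1cc(C[C@@H](COCc2ccccc2)O)ccc1OCc1ccccc1
F7 | step 5 | (R)-4-({1-(benzyloxy)-3-[4-(benzyloxy)-3-methoxyphenyl]propan-2-yl}oxy)-3,5-dimethoxybenzaldehyde | COc1cc(C[C@H](COCc2ccccc2)Oc2c(OC)cc(C=O)cc2OC)ccc1OCc1ccccc1
F8 | step 5 | (R)-4-({1-(benzyloxy)-3-[4-(benzyloxy)-3-methoxyphenyl]propan-2-yl}oxy)-3,5-dimethoxyphenyl formate | COc1cc(C[C@H](COCc2ccccc2)Oc2c(OC)cc(OC=O)cc2OC)ccc1OCc1ccccc1
F9 | step 5 | (R)-4-({1-(benzyloxy)-3-[4-(benzyloxy)-3-methoxyphenyl]propan-2-yl}oxy)-3,5-dimethoxyphenol | COc1cc(C[C@H](COCc2ccccc2)Oc2c(OC)cc(O)cc2OC)ccc1OCc1ccccc1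
F10 | step 4 | ethyl 2-[4-(benzyloxy)-2,6-dimethoxyphenoxy]-3-[4-(benzyloxy)-3-methoxyphenyl]-3-hydroxypropanoate (racemic, both diastereomers) | CCOC(=O)C(Oc1c(OC)cc(OCc2ccccc2)cc1OC)C(O)c1ccc(OCc2ccccc2)c(OC)c1
F11 | step 4 | ethyl 3-acetoxy-2-[4-(benzyloxy)-2,6-dimethoxyphenoxy]-3-[4-(benzyloxy)-3-methoxyphenyl]propanoate (racemic, both diastereomers) | CCOC(=O)C(Oc1c(OC)cc(OCc2ccccc2)cc1OC)C(OC(C)=O)c1ccc(OCc2ccccc2)c(OC)c1
A1 | alternative 1 | (4S,5S)-4-[4-(benzyloxy)-3-methoxyphenyl]-5-[(tert-butyldimethylsilyloxy)methyl]-2,2-dimethyl-1,3-dioxolane (trans) | COc1cc([C@@H]2OC(C)(C)O[C@H]2CO[Si](C)(C)C(C)(C)C)ccc1OCc1ccccc1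
A2 | alternative 1 | (4R,5S)-5-[(tert-butyldimethylsilyloxy)methyl]-2,2-dimethyl-1,3-dioxolane-4-carboxylic acid | OC(=O)[C@@H]1OC(C)(C)O[C@H]1CO[Si](C)(C)C(C)(C)C
A3 | alternative 1 | 1-(benzyloxy)-4-bromo-2-methoxybenzene | COc1cc(Br)ccc1OCc1ccccc1
A4 | alternative 2 | (1S,2S)-2-[2,6-dimethoxy-4-(triisopropylsilyloxy)phenoxy]-1-[3-methoxy-4-(triisopropylsilyloxy)phenyl]but-3-en-1-ol | COc1cc([C@H](O)[C@H](C=C)Oc2c(OC)cc(O[Si](C(C)C)(C(C)C)C(C)C)cc2OC)ccc1O[Si](C(C)C)(C(C)C)C(C)C
A5 | alternative 2 | 2-(allyloxy)-1,3-dimethoxy-5-(triisopropylsilyloxy)benzene | C=CCOc1c(OC)cc(O[Si](C(C)C)(C(C)C)C(C)C)cc1OC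
A6 | alternative 2 | 3-methoxy-4-(triisopropylsilyloxy)benzaldehyde | COc1cc(C=O)ccc1O[Si](C(C)C)(C(C)C)C(C)C
A7 | alternative 3 | ethyl (2R,3S)-2-[4-(benzyloxy)-2,6-dimethoxyphenoxy]-3-[4-(benzyloxy)-3-methoxyphenyl]-3-hydroxypropanoate | COc1cc([C@H](O)[C@H](C(=O)OCC)Oc2c(OC)cc(OCc3ccccc3)cc2OC)ccc1OCc1ccccc1
A8 | alternative 3 | ethyl 2-[4-(benzyloxy)-2,6-dimethoxyphenoxy]-3-[4-(benzyloxy)-3-methoxyphenyl]-3-oxopropanoate (racemic) | CCOC(=O)C(Oc1c(OC)cc(OCc2ccccc2)cc1OC)C(=O)c1ccc(OCc2ccccc2)c(OC)c1
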